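The route builds flavone ring A'' up on ring B instead of joining two finished arenes. Ring A'' is a phloroglucinol in which C8'' carries ring B (through C3') between O7'' and the pyranone oxygen on C8a''. A vinylketene–ynol ether benzannulation delivers exactly this 2-arylresorcinol motif. The precursor is a triisopropylsilyl ynol ether that already bears ring B, with O4' benzylated and chlorine at C1'. Heating it with 3-ethoxycyclobutenone forms C7''–C8'' and C4a''–C8a'' and closes ring A''. O7'' emerges free, O8a'' silylated and O5'' ethylated, which fixes the 8-aryl flavone. The chlorine later becomes boron for an enantioselective conjugate addition that sets C2.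

Key step: step 3

Locants: unprimed = flavanone rings A and C; single prime = ring B; double prime = flavone rings A'' and C''; triple prime = anisyl ring.

Assumption 1: the facial preference of the (pyridine-oxazoline)palladium catalyst towards chromones is taken to match that known for 3-substituted cyclohexenones, which gives 2S with the (R)-configured ligand; the antipodal ligand is equally available should the sense prove opposite.

Assumption 2: the C3'–C8'' axis has three ortho substituents and is treated as rotationally labile at room temperature, in keeping with a target formula that defines only C2.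

Step 1
Reactants: 1 methyl 5-chlorosalicylate
Product: 2 methyl 2-(benzyloxy)-5-chlorobenzoate
Conditions: BnBr, K2CO3, DMF, rt
Reagents that add atoms: benzyl bromide, BrCc1ccccc1
Why: Williamson etherification of the potassium phenoxide masks O4' with a group that tolerates organolithium bases, heat, fluoride and palladium catalysis and leaves by hydrogenolysis at the end, while the ester and the aryl chloride are untouched.

Step 2
Reactants: 2 methyl 2-(benzyloxy)-5-chlorobenzoate
Product: 5 {[2-(benzyloxy)-5-chlorophenyl]ethynyloxy}triisopropylsilane, via dibromoenolate 3 (not isolated), via lithium ynolate 4 (not isolated)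
Conditions: CH2Br2, lithium 2,2,6,6-tetramethylpiperidide (LiTMP), THF, −78 °C; LiN(SiMe3)2; n-BuLi, −78 °C → rt; iPr3SiOSO2CF3, −78 → 0 °C
Reagents that add atoms: dibromomethane, BrCBr; triisopropylsilyl trifluoromethanesulfonate, CC(C)[Si](OS(=O)(=O)C(F)(F)F)(C(C)C)C(C)C
Why: Kowalski ester homologation halted at the ynolate: LiCHBr2 is acylated by the ester, the dibromoketone is held as enolate 3, bromine–lithium exchange triggers a carbenoid 1,2-shift of the electron-rich aryl group to ynolate 4, and the bulky oxophilic silyl triflate traps it on oxygen; chlorine serves as the C1' handle because, unlike bromine, it does not exchange with n-BuLi at low temperature.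

Step 3
Reactants: 5 {[2-(benzyloxy)-5-chlorophenyl]ethynyloxy}triisopropylsilane; 6 3-ethoxycyclobut-2-en-1-one
Product: 11 2-[2-(benzyloxy)-5-chlorophenyl]-5-ethoxy-3-(triisopropylsilyloxy)phenol, via (1-ethoxyvinyl)ketene 7 (not isolated), via vinylcyclobutenone 8 (not isolated), via dienylketene 9 (not isolated), via cyclohexadienone 10 (not isolated)
Conditions: toluene, 80 → 110 °C, sealed vessel, 6 added in portions
Reagents that add atoms: none
Why: Heating opens 6 by a conrotatory four-electron electrocyclic reaction that breaks the C(=O)–CH2 bond and gives (1-ethoxyvinyl)ketene 7, which adds across the alkyne of 5 in a [2+2] cycloaddition to give vinylcyclobutenone 8; this event makes both new skeletal bonds, C7''–C8'' and C4a''–C8a''. Ring strain then drives a second four-electron opening of 8 to dienylketene 9, and ring A'' is closed by a disrotatory six-electron electrocyclisation (C6''–C7'') to dienone 10, whose tautomerisation to phenol 11 is the thermodynamic sink of the sequence. The closest known reaction type is the Danheiser benzannulation of cyclobutenones with trialkylsilyloxyalkynes, which gives resorcinol monosilyl ethers; the ethoxy group on C3 of 6 is a spectator donor and ends para to the aryl group as O5''. No stereocentre survives, because the sp3 carbon of 8 becomes aromatic C4a''. The selectivity needed is the orientation of the [2+2] step: donation from the silyloxy oxygen makes the aryl-bearing alkyne carbon the nucleophilic terminus, so it attacks the electrophilic central carbon of the ketene and ring B ends between the new hydroxyl (O7'') and the silyl ether (O8a''). The aryl chloride and the benzyl ether are inert under these neutral thermal conditions, and portionwise addition of 6 keeps the ketene concentration low so that its dimerisation and the acylation of 11 are held back.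

Step 4
Reactants: 11 2-[2-(benzyloxy)-5-chlorophenyl]-5-ethoxy-3-(triisopropylsilyloxy)phenol
Product: 12 {3-(benzyloxy)-2-[2-(benzyloxy)-5-chlorophenyl]-5-ethoxyphenoxy}triisopropylsilane
Conditions: BnBr, K2CO3, acetone, reflux
Reagents that add atoms: benzyl bromide, BrCc1ccccc1
Why: Williamson etherification of the only free phenol caps O7'' under anhydrous carbonate conditions that the hindered aryl triisopropylsilyl ether withstands, so O7'' and O8a'' remain distinguishable.

Step 5
Reactants: 12 {3-(benzyloxy)-2-[2-(benzyloxy)-5-chlorophenyl]-5-ethoxyphenoxy}triisopropylsilane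
Product: 13 3-(benzyloxy)-2-[2-(benzyloxy)-5-chlorophenyl]-5-ethoxyphenol
Conditions: Bu4NF, AcOH, THF, 0 °C
Reagents that add atoms: none
Why: Fluoride-induced Si–O cleavage, driven by the strong Si–F bond, releases O8a'' as the only free phenol, and the acetic acid buffer keeps the medium non-basic.

Step 6
Reactants: 13 3-(benzyloxy)-2-[2-(benzyloxy)-5-chlorophenyl]-5-ethoxyphenol
Product: 14 4-(benzyloxy)-3-[2-(benzyloxy)-5-chlorophenyl]-6-ethoxy-2-hydroxybenzaldehyde
Conditions: MgCl2, Et3N, (CH2O)n, MeCN, reflux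
Reagents that add atoms: paraformaldehyde (formaldehyde unit), C=O
Why: Casnati–Skattebøl ortho-formylation delivers formaldehyde inside the magnesium phenoxide chelate to an ortho carbon only and oxidises the resulting benzylic alkoxide by hydride transfer to a second formaldehyde, so with C8'' blocked the formyl group can enter only at C4a'' and never at the para carbon C6'', without the strong Lewis acids that would strip benzyl ethers.

Step 7
Reactants: 14 4-(benzyloxy)-3-[2-(benzyloxy)-5-chlorophenyl]-6-ethoxy-2-hydroxybenzaldehyde; 15 1-ethynyl-4-methoxybenzene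
Product: 17 3-(benzyloxy)-2-[2-(benzyloxy)-5-chlorophenyl]-5-ethoxy-6-[1-hydroxy-3-(4-methoxyphenyl)prop-2-yn-1-yl]phenol (racemic), via lithium acetylide 16 (not isolated)
Conditions: 15 (2.5 equiv), n-BuLi, THF, −78 °C; then 14, −78 → 0 °C; aq NH4Cl; crude product carried on
Reagents that add atoms: none
Why: In this 1,2-addition of a lithium acetylide to an aldehyde the first equivalent of 16 deprotonates the phenol and the second adds to the formyl carbon, giving the acid-sensitive carbinol as a racemate whose stereocentre is erased by the oxidation in step 8.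

Step 8
Reactants: 17 3-(benzyloxy)-2-[2-(benzyloxy)-5-chlorophenyl]-5-ethoxy-6-[1-hydroxy-3-(4-methoxyphenyl)prop-2-yn-1-yl]phenol
Product: 19 7-(benzyloxy)-8-[2-(benzyloxy)-5-chlorophenyl]-5-ethoxy-2-(4-methoxyphenyl)-4H-chromen-4-one, via ynone 18 (not isolated)
Conditions: MnO2, CH2Cl2, rt; filtration, concentration; DMAP (20 mol %), DMF, 40 °C
Reagents that add atoms: none
Why: MnO2 oxidation of the benzylic propargylic alcohol gives o-hydroxyaryl ynone 18, and nucleophilic catalysis by DMAP (conjugate addition to the ynone, then addition–elimination by the phenoxide at the β-carbon) steers the closure into the 6-endo mode, so O8a'', the only free phenol, becomes O1'' and the 8-aryl flavone is the only possible constitution.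

Step 9
Reactants: 19 7-(benzyloxy)-8-[2-(benzyloxy)-5-chlorophenyl]-5-ethoxy-2-(4-methoxyphenyl)-4H-chromen-4-one
Product: 20 7-(benzyloxy)-8-[2-(benzyloxy)-5-chlorophenyl]-5-hydroxy-2-(4-methoxyphenyl)-4H-chromen-4-one
Conditions: BCl3 (1.1 equiv), CH2Cl2, −78 → 0 °C; then H2O
Reagents that add atoms: none
Why: In this chelation-directed ether cleavage BCl3 binds the strongly basic pyranone carbonyl, closes a six-membered chelate with the peri O5'' and chloride removes the ethyl group by SN2, while a single equivalent held at the carbonyl spares both benzyl ethers and the remote anisyl methyl ether, and running it before C2 exists keeps Lewis acid away from the flavanone.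

Step 10
Reactants: 20 7-(benzyloxy)-8-[2-(benzyloxy)-5-chlorophenyl]-5-hydroxy-2-(4-methoxyphenyl)-4H-chromen-4-one
Product: 21 {4-(benzyloxy)-3-[7-(benzyloxy)-5-hydroxy-2-(4-methoxyphenyl)-4-oxo-4H-chromen-8-yl]phenyl}boronic acid
Conditions: B2(OH)4, Pd(OAc)2 (2 mol %), XPhos (4 mol %), KOAc, EtOH–THF, 80 °C
Reagents that add atoms: tetrahydroxydiboron, OB(O)B(O)O
Why: In this Miyaura-type borylation the bulky electron-rich biarylphosphine allows zerovalent palladium to insert into the C1'–Cl bond para to an alkoxy group, and acetate-assisted transmetalation with tetrahydroxydiboron gives directly the free boronic acid that step 13 needs, the hydrogen-bonded 5''-hydroxyl being too weakly acidic to interfere with KOAc.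

Step 11
Reactants: 22 2,4,6-trihydroxyacetophenone
Product: 23 1-[2,4-bis(benzyloxy)-6-hydroxyphenyl]ethan-1-one
Conditions: BnBr (2.1 equiv), K2CO3, DMF, rt → 60 °C
Reagents that add atoms: benzyl bromide, BrCc1ccccc1
Why: Williamson etherification under weak base with two equivalents of halide leaves one ortho hydroxyl free, because once a single hydroxyl hydrogen-bonded to the acetyl carbonyl remains it is the least nucleophilic oxygen.

Step 12
Reactants: 23 1-[2,4-bis(benzyloxy)-6-hydroxyphenyl]ethan-1-one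
Product: 25 5,7-bis(benzyloxy)-4H-chromen-4-one, via enaminone 24 (not isolated)
Conditions: Me2NCH(OMe)2, toluene, 95 °C; then aq HCl, CH2Cl2, 40 °C
Reagents that add atoms: N,N-dimethylformamide dimethyl acetal, COC(OC)N(C)C
Why: In this enaminone chromone synthesis the methyl ketone condenses with the amide acetal to 24, and acid triggers conjugate addition of the free phenol and loss of dimethylamine, closing the 2-unsubstituted pyranone.

Step 13
Reactants: 21 {4-(benzyloxy)-3-[7-(benzyloxy)-5-hydroxy-2-(4-methoxyphenyl)-4-oxo-4H-chromen-8-yl]phenyl}boronic acid; 25 5,7-bis(benzyloxy)-4H-chromen-4-one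
Product: 26 (2S)-5,7-bis(benzyloxy)-2-{4-(benzyloxy)-3-[7-(benzyloxy)-5-hydroxy-2-(4-methoxyphenyl)-4-oxo-4H-chromen-8-yl]phenyl}-2,3-dihydro-4H-chromen-4-one
Conditions: Pd(OCOCF3)2 (10 mol %), (R)-4-tert-butyl-2-(pyridin-2-yl)-4,5-dihydrooxazole (12 mol %), NH4PF6 (30 mol %), H2O (5 equiv), ClCH2CH2Cl, 60 °C, 25 in excess
Reagents that add atoms: none
Why: In this enantioselective conjugate addition of an arylboronic acid catalysed by divalent palladium, transmetalation gives a cationic ligand-bound aryl–palladium species that inserts the C2=C3 bond of 25 in the enantio-determining step, the tert-butyl group of the oxazoline shielding one face so that ring B arrives on the face giving 2S, and water protonates the palladium enolate, while the 2-aryl-substituted enone of the flavone half is too hindered to compete as acceptor.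

Step 14
Reactants: 26 (2S)-5,7-bis(benzyloxy)-2-{4-(benzyloxy)-3-[7-(benzyloxy)-5-hydroxy-2-(4-methoxyphenyl)-4-oxo-4H-chromen-8-yl]phenyl}-2,3-dihydro-4H-chromen-4-one
Product: 27 2,3-dihydropodocarpusflavone A, (2S)
Conditions: H2 (1 atm), Pd/C (10 wt % Pd), EtOAc–MeOH, rt
Reagents that add atoms: none
Why: Heterogeneous hydrogenolysis cleaves the four O–benzyl bonds under neutral conditions in which neither retro-oxa-Michael opening at C2 nor cleavage of the anisyl methyl ether can occur, and the conjugated carbonyl groups and the flavone C2''=C3'' bond are not reduced at ambient pressure.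

Compound list
1 | methyl 5-chlorosalicylate | COC(=O)c1cc(Cl)ccc1O | starting material
2 | methyl 2-(benzyloxy)-5-chlorobenzoate | COC(=O)c1cc(Cl)ccc1OCc1ccccc1 | intermediate
3 | lithium 1-[2-(benzyloxy)-5-chlorophenyl]-2,2-dibromoethen-1-olate | [Li+].[O-]C(=C(Br)Br)c1cc(Cl)ccc1OCc1ccccc1 | intermediate
4 | lithium [2-(benzyloxy)-5-chlorophenyl]ethynolate | [Li+].[O-]C#Cc1cc(Cl)ccc1OCc1ccccc1 | intermediate
5 | {[2-(benzyloxy)-5-chlorophenyl]ethynyloxy}triisopropylsilane | CC(C)[Si](OC#Cc1cc(Cl)ccc1OCc1ccccc1)(C(C)C)C(C)C | intermediate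
6 | 3-ethoxycyclobut-2-en-1-one | CCOC1=CC(=O)C1 | starting material
7 | 3-ethoxybuta-1,3-dien-1-one, (1-ethoxyvinyl)ketene | C=C(OCC)C=C=O | intermediate
8 | 2-[2-(benzyloxy)-5-chlorophenyl]-4-(1-ethoxyvinyl)-3-(triisopropylsilyloxy)cyclobut-2-en-1-one (racemic) | CCOC(=C)C1C(=O)C(c2cc(Cl)ccc2OCc2ccccc2)=C1O[Si](C(C)C)(C(C)C)C(C)C | intermediate
9 | 2-[2-(benzyloxy)-5-chlorophenyl]-5-ethoxy-3-(triisopropylsilyloxy)hexa-1,3,5-trien-1-one (ketene carbon chain and ethoxyvinyl group cis on C3=C4) | O=C=C(c1cc(Cl)ccc1OCc1ccccc1)/C(O[Si](C(C)C)(C(C)C)C(C)C)=C\C(=C)OCC | intermediate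
10 | 2-[2-(benzyloxy)-5-chlorophenyl]-5-ethoxy-3-(triisopropylsilyloxy)cyclohexa-2,4-dien-1-one | CCOC1=CC(O[Si](C(C)C)(C(C)C)C(C)C)=C(c2cc(Cl)ccc2OCc2ccccc2)C(=O)C1 | intermediate
11 | 2-[2-(benzyloxy)-5-chlorophenyl]-5-ethoxy-3-(triisopropylsilyloxy)phenol | CCOc1cc(O)c(-c2cc(Cl)ccc2OCc2ccccc2)c(O[Si](C(C)C)(C(C)C)C(C)C)c1 | intermediate
12 | {3-(benzyloxy)-2-[2-(benzyloxy)-5-chlorophenyl]-5-ethoxyphenoxy}triisopropylsilane | CCOc1cc(OCc2ccccc2)c(-c2cc(Cl)ccc2OCc2ccccc2)c(O[Si](C(C)C)(C(C)C)C(C)C)c1 | intermediate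
13 | 3-(benzyloxy)-2-[2-(benzyloxy)-5-chlorophenyl]-5-ethoxyphenol | CCOc1cc(O)c(-c2cc(Cl)ccc2OCc2ccccc2)c(OCc2ccccc2)c1 | intermediate
14 | 4-(benzyloxy)-3-[2-(benzyloxy)-5-chlorophenyl]-6-ethoxy-2-hydroxybenzaldehyde | CCOc1c(C=O)c(O)c(-c2cc(Cl)ccc2OCc2ccccc2)c(OCc2ccccc2)c1 | intermediate
15 | 1-ethynyl-4-methoxybenzene | C#Cc1ccc(OC)cc1 | starting material
16 | lithium (4-methoxyphenyl)acetylide | [Li+].[C-]#Cc1ccc(OC)cc1 | intermediate
17 | 3-(benzyloxy)-2-[2-(benzyloxy)-5-chlorophenyl]-5-ethoxy-6-[1-hydroxy-3-(4-methoxyphenyl)prop-2-yn-1-yl]phenol (racemic) | CCOc1cc(OCc2ccccc2)c(-c2cc(Cl)ccc2OCc2ccccc2)c(O)c1C(O)C#Cc1ccc(OC)cc1 | intermediate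
18 | 1-{4-(benzyloxy)-3-[2-(benzyloxy)-5-chlorophenyl]-6-ethoxy-2-hydroxyphenyl}-3-(4-methoxyphenyl)prop-2-yn-1-one | CCOc1cc(OCc2ccccc2)c(-c2cc(Cl)ccc2OCc2ccccc2)c(O)c1C(=O)C#Cc1ccc(OC)cc1 | intermediate
19 | 7-(benzyloxy)-8-[2-(benzyloxy)-5-chlorophenyl]-5-ethoxy-2-(4-methoxyphenyl)-4H-chromen-4-one | COc1ccc(-c2cc(=O)c3c(OCC)cc(OCc4ccccc4)c(-c4cc(Cl)ccc4OCc4ccccc4)c3o2)cc1 | intermediate
20 | 7-(benzyloxy)-8-[2-(benzyloxy)-5-chlorophenyl]-5-hydroxy-2-(4-methoxyphenyl)-4H-chromen-4-one | COc1ccc(-c2cc(=O)c3c(O)cc(OCc4ccccc4)c(-c4cc(Cl)ccc4OCc4ccccc4)c3o2)cc1 | intermediate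
21 | {4-(benzyloxy)-3-[7-(benzyloxy)-5-hydroxy-2-(4-methoxyphenyl)-4-oxo-4H-chromen-8-yl]phenyl}boronic acid | COc1ccc(-c2cc(=O)c3c(O)cc(OCc4ccccc4)c(-c4cc(B(O)O)ccc4OCc4ccccc4)c3o2)cc1 | intermediate
22 | 2,4,6-trihydroxyacetophenone | CC(=O)c1c(O)cc(O)cc1O | starting material
23 | 1-[2,4-bis(benzyloxy)-6-hydroxyphenyl]ethan-1-one | CC(=O)c1c(O)cc(OCc2ccccc2)cc1OCc1ccccc1 | intermediate
24 | (E)-1-[2,4-bis(benzyloxy)-6-hydroxyphenyl]-3-(dimethylamino)prop-2-en-1-one | CN(C)/C=C/C(=O)c1c(O)cc(OCc2ccccc2)cc1OCc1ccccc1 | intermediate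
25 | 5,7-bis(benzyloxy)-4H-chromen-4-one | O=c1ccoc2cc(OCc3ccccc3)cc(OCc3ccccc3)c12 | intermediate
26 | (2S)-5,7-bis(benzyloxy)-2-{4-(benzyloxy)-3-[7-(benzyloxy)-5-hydroxy-2-(4-methoxyphenyl)-4-oxo-4H-chromen-8-yl]phenyl}-2,3-dihydro-4H-chromen-4-one | COc1ccc(-c2cc(=O)c3c(O)cc(OCc4ccccc4)c(-c4cc([C@@H]5CC(=O)c6c(OCc7ccccc7)cc(OCc7ccccc7)cc6O5)ccc4OCc4ccccc4)c3o2)cc1 | intermediate
27 | 2,3-dihydropodocarpusflavone A, (2S) | COc1ccc(-c2cc(=O)c3c(O)cc(O)c(-c4cc([C@@H]5CC(=O)c6c(O)cc(O)cc6O5)ccc4O)c3o2)cc1 | target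

Total step count: 14. Longest linear sequence: 12 (steps 1–10, 13, 14).

Steps most likely to fail

Step 3. The hindered aryl ynol ether may lose the race for ketene 7 to ketene dimerisation or to acylation of the phenol product. It may also undergo a silyl shift to a silylketene at the temperature that the donor-stabilised cyclobutenone needs for opening.

The fallback replaces ring construction by biaryl cross-coupling. It sets out from 23 and comes back at 20.
- Claisen–Schmidt condensation of 23 with 4-methoxybenzaldehyde (KOH, EtOH) would give (E)-1-[2,4-bis(benzyloxy)-6-hydroxyphenyl]-3-(4-methoxyphenyl)prop-2-en-1-one F1.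
- Oxidative cyclisation (catalytic I2, DMSO, 130 °C) would give 5,7-bis(benzyloxy)-2-(4-methoxyphenyl)-4H-chromen-4-one F2.
- Iodination with N-iodosuccinimide in DMF favours C8 in fully O-alkylated 5,7-dioxygenated flavones and would give 5,7-bis(benzyloxy)-8-iodo-2-(4-methoxyphenyl)-4H-chromen-4-one F3.
- Suzuki–Miyaura coupling with commercial [2-(benzyloxy)-5-chlorophenyl]boronic acid (Pd(PPh3)4, K2CO3, dioxane–H2O) engages C–I but not C–Cl and would give 5,7-bis(benzyloxy)-8-[2-(benzyloxy)-5-chlorophenyl]-2-(4-methoxyphenyl)-4H-chromen-4-one F4.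
- Chelation-controlled removal of the peri benzyl group (BCl3, 1 equiv, CH2Cl2, −78 °C) then leads to 20.

Step 13. Facial selectivity may erode with a para-alkoxy, electron-rich aryl donor. Protodeboronation may also outrun insertion into the electron-rich chromone.

The fallback separates C–C bond formation from stereocontrol. It sets out from 21 and 25 and comes back at 26.
- The addition is run with the achiral ligand 2,2'-bipyridine and Pd(OCOCF3)2 to give racemic 5,7-bis(benzyloxy)-2-{4-(benzyloxy)-3-[7-(benzyloxy)-5-hydroxy-2-(4-methoxyphenyl)-4-oxo-4H-chromen-8-yl]phenyl}-2,3-dihydro-4H-chromen-4-one F5.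
- F5 is then subjected to kinetic resolution by Noyori-type asymmetric transfer hydrogenation (Cp*RhCl[(R,R)-TsDPEN], HCO2H/Et3N, EtOAc).
- The 2R enantiomer is the matched one, since hydride delivery anti to the C2 aryl group creates 4R. It should be reduced to 7-(benzyloxy)-8-{2-(benzyloxy)-5-[(2R,4R)-5,7-bis(benzyloxy)-4-hydroxy-3,4-dihydro-2H-chromen-2-yl]phenyl}-5-hydroxy-2-(4-methoxyphenyl)-4H-chromen-4-one F6.
- The unreacted 2S ketone 26 is separated from F6 by chromatography.

Step 9. Benzyl ethers may be lost together with the ethyl group, or chloride attack on the ethyl carbon may stall at the temperature that the benzyl ethers tolerate.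

The fallback gives up selective cleavage in favour of exhaustive cleavage and selective re-protection. It sets out from 19 and comes back at 20.
- Excess BCl3 (CH2Cl2, −78 °C → rt) removes the ethyl and both benzyl groups and spares the anisyl methyl ether. This gives 8-(5-chloro-2-hydroxyphenyl)-5,7-dihydroxy-2-(4-methoxyphenyl)-4H-chromen-4-one F7.
- BnBr (2.1 equiv) and K2CO3 in acetone re-benzylate O7'' and O4' only, because the 5''-hydroxyl chelated to the carbonyl is not alkylated under these conditions.

Further compounds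
F1 | step 3 | (E)-1-[2,4-bis(benzyloxy)-6-hydroxyphenyl]-3-(4-methoxyphenyl)prop-2-en-1-one | COc1ccc(/C=C/C(=O)c2c(O)cc(OCc3ccccc3)cc2OCc2ccccc2)cc1
F2 | step 3 | 5,7-bis(benzyloxy)-2-(4-methoxyphenyl)-4H-chromen-4-one | COc1ccc(-c2cc(=O)c3c(OCc4ccccc4)cc(OCc4ccccc4)cc3o2)cc1
F3 | step 3 | 5,7-bis(benzyloxy)-8-iodo-2-(4-methoxyphenyl)-4H-chromen-4-one | COc1ccc(-c2cc(=O)c3c(OCc4ccccc4)cc(OCc4ccccc4)c(I)c3o2)cc1
F4 | step 3 | 5,7-bis(benzyloxy)-8-[2-(benzyloxy)-5-chlorophenyl]-2-(4-methoxyphenyl)-4H-chromen-4-one | COc1ccc(-c2cc(=O)c3c(OCc4ccccc4)cc(OCc4ccccc4)c(-c4cc(Cl)ccc4OCc4ccccc4)c3o2)cc1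
F5 | step 13 | racemic 5,7-bis(benzyloxy)-2-{4-(benzyloxy)-3-[7-(benzyloxy)-5-hydroxy-2-(4-methoxyphenyl)-4-oxo-4H-chromen-8-yl]phenyl}-2,3-dihydro-4H-chromen-4-one | COc1ccc(-c2cc(=O)c3c(O)cc(OCc4ccccc4)c(-c4cc(C5CC(=O)c6c(OCc7ccccc7)cc(OCc7ccccc7)cc6O5)ccc4OCc4ccccc4)c3o2)cc1
F6 | step 13 | 7-(benzyloxy)-8-{2-(benzyloxy)-5-[(2R,4R)-5,7-bis(benzyloxy)-4-hydroxy-3,4-dihydro-2H-chromen-2-yl]phenyl}-5-hydroxy-2-(4-methoxyphenyl)-4H-chromen-4-one | COc1ccc(-c2cc(=O)c3c(O)cc(OCc4ccccc4)c(-c4cc([C@H]5C[C@@H](O)c6c(OCc7ccccc7)cc(OCc7ccccc7)cc6O5)ccc4OCc4ccccc4)c3o2)cc1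
F7 | step 9 | 8-(5-chloro-2-hydroxyphenyl)-5,7-dihydroxy-2-(4-methoxyphenyl)-4H-chromen-4-one | COc1ccc(-c2cc(=O)c3c(O)cc(O)c(-c4cc(Cl)ccc4O)c3o2)cc1
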